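The route rests on the C4–C4a disconnection of the (2S)-flavanone: ring C is closed by intramolecular Friedel–Crafts acylation of an (S)-3-aryloxy-3-phenylpropanoic acid whose stereocentre (future C2) comes from a Mitsunobu inversion. The step exploits the symmetry of ring A in the open precursor: the two carbons ortho to the ether oxygen O1 (future C4a and C8) are equivalent about the axis through the O1-bearing carbon (C8a) and the pyronylmethyl-bearing carbon (C6), so one operation forms ring C and fixes the side chain at C6 with C8 free. The precursor is a 3,5-dimethoxyphenyl ether carrying the O-benzylated pyronylmethyl group para to oxygen; C8 iodination, carbonylative coupling and ether cleavage finish the target.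

Key step: step 7

Assumption: the target is taken as the (2S)-flavanone drawn, the pyrone is written throughout as its 4-oxy-2-pyranone tautomer, and any 2-benzyloxy-4-pyranone regioisomer formed in step 5 is expected to converge on the same target in step 11.

Step 1
Reactants: 1 pentan-3-one
Product: 2 3-(trimethylsilyloxy)pent-2-ene (E/Z mixture)
Conditions: TMSCl, Et3N, DMF, 80 °C; pentane extraction, distillation
Reagents that add atoms: chlorotrimethylsilane, C[Si](C)(C)Cl
Why: Silyl enol ether formation from a symmetric ketone can give only one constitutional isomer, and the alkene geometry is irrelevant because this carbon becomes aromatic C5 of the pyrone.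

Step 2
Reactants: 2 3-(trimethylsilyloxy)pent-2-ene; 3 malonyl dichloride
Product: 4 6-ethyl-4-hydroxy-5-methyl-2H-pyran-2-one
Conditions: Et2O, −78 °C → rt; aqueous work-up
Reagents that add atoms: none
Why: C-acylation of the silyl enol ether by one acid chloride, then enol O-acylation by the second (acylation–lactonisation), is the established way to a 4-hydroxy-2-pyranone from a silyl enol ether and malonyl dichloride.

Step 3
Reactants: 5 4-hydroxy-2,6-dimethoxybenzaldehyde; 6 ethyl (3R)-3-hydroxy-3-phenylpropanoate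
Product: 7 ethyl (3S)-3-(4-formyl-3,5-dimethoxyphenoxy)-3-phenylpropanoate
Conditions: PPh3, DIAD, THF, 0 °C → rt
Reagents that add atoms: none
Why: Mitsunobu etherification: the phenoxide displaces the oxyphosphonium-activated benzylic alcohol by SN2 with inversion, turning (R)-6 into the (S)-ether and so setting the future C2, and the acidic para-formyl phenol should keep dehydration to ethyl cinnamate in check.

Step 4
Reactants: 4 6-ethyl-4-hydroxy-5-methyl-2H-pyran-2-one; 7 ethyl (3S)-3-(4-formyl-3,5-dimethoxyphenoxy)-3-phenylpropanoate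
Product: 9 ethyl (3S)-3-{4-[(6-ethyl-4-hydroxy-5-methyl-2-oxo-2H-pyran-3-yl)methyl]-3,5-dimethoxyphenoxy}-3-phenylpropanoate, via Knoevenagel adduct 8 (not isolated)
Conditions: L-proline (20 mol%), Hantzsch ester (1.1 equiv), CH2Cl2, rt
Reagents that add atoms: none
Why: Organocatalytic three-component reductive alkylation: proline-promoted Knoevenagel condensation at C3 of the pyrone gives the arylidene-dione 8, which is reduced in the flask by conjugate hydride transfer from the Hantzsch ester before a second pyrone can add.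

Step 5
Reactants: 9 ethyl (3S)-3-{4-[(6-ethyl-4-hydroxy-5-methyl-2-oxo-2H-pyran-3-yl)methyl]-3,5-dimethoxyphenoxy}-3-phenylpropanoate
Product: 10 ethyl (3S)-3-{4-[(4-benzyloxy-6-ethyl-5-methyl-2-oxo-2H-pyran-3-yl)methyl]-3,5-dimethoxyphenoxy}-3-phenylpropanoate
Conditions: BnOH, PPh3, DIAD, THF, 0 °C → rt
Reagents that add atoms: benzyl alcohol, OCc1ccccc1
Why: Mitsunobu O-alkylation of the acidic pyrone enol (a vinylogous carboxylic acid) under neutral conditions avoids C3-benzylation and installs an ether that should survive steps 6–10 yet fall to BCl3 at low temperature.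

Step 6
Reactants: 10 ethyl (3S)-3-{4-[(4-benzyloxy-6-ethyl-5-methyl-2-oxo-2H-pyran-3-yl)methyl]-3,5-dimethoxyphenoxy}-3-phenylpropanoate
Product: 11 (3S)-3-{4-[(4-benzyloxy-6-ethyl-5-methyl-2-oxo-2H-pyran-3-yl)methyl]-3,5-dimethoxyphenoxy}-3-phenylpropanoic acid
Conditions: LiOH·H2O, THF/H2O, 0 °C → rt; then 1 M HCl to pH 3
Reagents that add atoms: lithium hydroxide, [Li+].[OH-]
Why: Ester saponification; the fully substituted alkoxypyranone should resist hydroxide at 0 °C, and the electron-rich aryloxide is a poor leaving group for E1cB loss, so the stereocentre is not disturbed.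

Step 7
Reactants: 11 (3S)-3-{4-[(4-benzyloxy-6-ethyl-5-methyl-2-oxo-2H-pyran-3-yl)methyl]-3,5-dimethoxyphenoxy}-3-phenylpropanoic acid
Product: 13 (2S)-6-[(4-benzyloxy-6-ethyl-5-methyl-2-oxo-2H-pyran-3-yl)methyl]-5,7-dimethoxy-2-phenylchroman-4-one, via mixed trifluoroacetic anhydride 12 (not isolated)
Conditions: (CF3CO)2O (2 equiv), CH2Cl2, 0 °C → rt; NaHCO3 quench
Reagents that add atoms: none
Why: The acid is converted into mixed anhydride 12, whose acyl carbon is attacked by the ring carbon ortho to the ether oxygen and para to a methoxy group, and proton loss from the arenium ion restores ring A; this is an intramolecular Friedel–Crafts acylation of the kind used to close chroman-4-ones from 3-aryloxypropanoic acids. Ring C forms by 6-exo-trig closure at the acyl carbon, which creates the C4–C4a bond. No stereocentre is created, and C2 should keep the (S) configuration set in step 3 because trifluoroacetic acid in CH2Cl2 at or below room temperature, without a strong Lewis acid, is too weak to ionise or eliminate the benzylic C2–O1 bond. The step needs regioselectivity between the two carbons ortho to O1, and the substrate secures it because the two methoxy groups flank the pyronylmethyl carbon symmetrically, so both carbons are equivalent and only the flavanone with the side chain on C6 and C8 unsubstituted can form. Intramolecular six-membered closure onto a triply oxygenated ring should outrun intermolecular trifluoroacetylation, and the new ketone deactivates C8 afterwards.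

Step 8
Reactants: 13 (2S)-6-[(4-benzyloxy-6-ethyl-5-methyl-2-oxo-2H-pyran-3-yl)methyl]-5,7-dimethoxy-2-phenylchroman-4-one
Product: 14 (2S)-6-[(4-benzyloxy-6-ethyl-5-methyl-2-oxo-2H-pyran-3-yl)methyl]-8-iodo-5,7-dimethoxy-2-phenylchroman-4-one
Conditions: NIS, TFA (cat.), MeCN, 0 °C → rt, dark
Reagents that add atoms: N-iodosuccinimide, O=C1CCC(=O)N1I
Why: Electrophilic aromatic iodination: C8, ortho to O1 and to the C7 methoxy group and para to the C5 methoxy group, is the only unsubstituted activated arene carbon, since both nucleophilic pyrone carbons are substituted.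

Step 9
Reactants: 15 2-methylprop-1-enylmagnesium bromide; 16 tributyltin chloride
Product: 17 tributyl(2-methylprop-1-enyl)stannane
Conditions: THF, 0 °C → rt
Reagents that add atoms: none
Why: Transmetalation of the alkenyl Grignard reagent onto tin (nucleophilic substitution at tin) is the standard preparation of an alkenylstannane.

Step 10
Reactants: 14 (2S)-6-[(4-benzyloxy-6-ethyl-5-methyl-2-oxo-2H-pyran-3-yl)methyl]-8-iodo-5,7-dimethoxy-2-phenylchroman-4-one; 17 tributyl(2-methylprop-1-enyl)stannane
Product: 18 (2S)-6-[(4-benzyloxy-6-ethyl-5-methyl-2-oxo-2H-pyran-3-yl)methyl]-5,7-dimethoxy-8-(3-methylbut-2-enoyl)-2-phenylchroman-4-one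
Conditions: Pd2(dba)3 (5 mol%), AsPh3 (20 mol%), LiCl, CO (3 atm), NMP, 60 °C
Reagents that add atoms: carbon monoxide, [C-]#[O+]
Why: Carbonylative Stille coupling: oxidative addition of zerovalent palladium into the C8–I bond, CO insertion and transmetalation/reductive elimination with the alkenylstannane should deliver the senecioyl ketone under neutral, base-free conditions that leave C2 and the C3 hydrogens untouched.

Step 11
Reactants: 18 (2S)-6-[(4-benzyloxy-6-ethyl-5-methyl-2-oxo-2H-pyran-3-yl)methyl]-5,7-dimethoxy-8-(3-methylbut-2-enoyl)-2-phenylchroman-4-one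
Product: 19 (2S)-6-[(6-ethyl-4-hydroxy-5-methyl-2-oxo-2H-pyran-3-yl)methyl]-5,7-dihydroxy-8-(3-methylbut-2-enoyl)-2-phenylchroman-4-one
Conditions: BCl3 (1 M in CH2Cl2, 6 equiv), C6HMe5 (3 equiv), CH2Cl2, −78 → 0 °C; MeOH quench at −78 °C, then aqueous NaHCO3
Reagents that add atoms: none
Why: Lewis-acid ether cleavage with BCl3: each ring A methyl ether sits next to a chelating carbonyl (C5–OMe to C4=O, C7–OMe to the C8 ketone) and the pyrone benzyl ether is a vinylogous benzyl ester, so all three should cleave at low temperature with pentamethylbenzene trapping the benzyl cation, cold enough to suppress addition of the C7 oxygen to the enone and opening of ring C.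

Compound list
1 | pentan-3-one | CCC(=O)CC | starting material
2 | 3-(trimethylsilyloxy)pent-2-ene (E/Z mixture, geometry not defined) | CC=C(CC)O[Si](C)(C)C | intermediate
3 | malonyl dichloride | O=C(Cl)CC(Cl)=O | starting material
4 | 6-ethyl-4-hydroxy-5-methyl-2H-pyran-2-one | CCc1oc(=O)cc(O)c1C | intermediate
5 | 4-hydroxy-2,6-dimethoxybenzaldehyde | COc1cc(O)cc(OC)c1C=O | starting material
6 | ethyl (3R)-3-hydroxy-3-phenylpropanoate | CCOC(=O)C[C@@H](O)c1ccccc1 | starting material
7 | ethyl (3S)-3-(4-formyl-3,5-dimethoxyphenoxy)-3-phenylpropanoate | CCOC(=O)C[C@@H](c1ccccc1)Oc1cc(OC)c(C=O)c(OC)c1 | intermediate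
8 | Knoevenagel adduct: ethyl (3S)-3-{4-[(6-ethyl-5-methyl-2,4-dioxo-2H-pyran-3(4H)-ylidene)methyl]-3,5-dimethoxyphenoxy}-3-phenylpropanoate (alkene geometry not defined) | CCOC(=O)C[C@@H](c1ccccc1)Oc1cc(OC)c(C=C2C(=O)OC(CC)=C(C)C2=O)c(OC)c1 | intermediate (not isolated)
9 | ethyl (3S)-3-{4-[(6-ethyl-4-hydroxy-5-methyl-2-oxo-2H-pyran-3-yl)methyl]-3,5-dimethoxyphenoxy}-3-phenylpropanoate | CCOC(=O)C[C@@H](c1ccccc1)Oc1cc(OC)c(Cc2c(O)c(C)c(CC)oc2=O)c(OC)c1 | intermediate
10 | ethyl (3S)-3-{4-[(4-benzyloxy-6-ethyl-5-methyl-2-oxo-2H-pyran-3-yl)methyl]-3,5-dimethoxyphenoxy}-3-phenylpropanoate | CCOC(=O)C[C@@H](c1ccccc1)Oc1cc(OC)c(Cc2c(OCc3ccccc3)c(C)c(CC)oc2=O)c(OC)c1 | intermediate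
11 | (3S)-3-{4-[(4-benzyloxy-6-ethyl-5-methyl-2-oxo-2H-pyran-3-yl)methyl]-3,5-dimethoxyphenoxy}-3-phenylpropanoic acid | OC(=O)C[C@@H](c1ccccc1)Oc1cc(OC)c(Cc2c(OCc3ccccc3)c(C)c(CC)oc2=O)c(OC)c1 | intermediate
12 | mixed anhydride of 11 with trifluoroacetic acid | O=C(C[C@@H](c1ccccc1)Oc1cc(OC)c(Cc2c(OCc3ccccc3)c(C)c(CC)oc2=O)c(OC)c1)OC(=O)C(F)(F)F | intermediate (not isolated)
13 | (2S)-6-[(4-benzyloxy-6-ethyl-5-methyl-2-oxo-2H-pyran-3-yl)methyl]-5,7-dimethoxy-2-phenylchroman-4-one | O=C1C[C@@H](c2ccccc2)Oc2cc(OC)c(Cc3c(OCc4ccccc4)c(C)c(CC)oc3=O)c(OC)c21 | intermediate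
14 | (2S)-6-[(4-benzyloxy-6-ethyl-5-methyl-2-oxo-2H-pyran-3-yl)methyl]-8-iodo-5,7-dimethoxy-2-phenylchroman-4-one | O=C1C[C@@H](c2ccccc2)Oc2c(I)c(OC)c(Cc3c(OCc4ccccc4)c(C)c(CC)oc3=O)c(OC)c21 | intermediate
15 | 2-methylprop-1-enylmagnesium bromide (solution in THF) | CC(C)=C[Mg]Br | starting material
16 | tributyltin chloride | CCCC[Sn](Cl)(CCCC)CCCC | starting material
17 | tributyl(2-methylprop-1-enyl)stannane | CC(C)=C[Sn](CCCC)(CCCC)CCCC | intermediate
18 | (2S)-6-[(4-benzyloxy-6-ethyl-5-methyl-2-oxo-2H-pyran-3-yl)methyl]-5,7-dimethoxy-8-(3-methylbut-2-enoyl)-2-phenylchroman-4-one | O=C1C[C@@H](c2ccccc2)Oc2c(C(=O)C=C(C)C)c(OC)c(Cc3c(OCc4ccccc4)c(C)c(CC)oc3=O)c(OC)c21 | intermediate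
19 | (2S)-6-[(6-ethyl-4-hydroxy-5-methyl-2-oxo-2H-pyran-3-yl)methyl]-5,7-dihydroxy-8-(3-methylbut-2-enoyl)-2-phenylchroman-4-one | CCc1oc(=O)c(Cc2c(O)c(C(=O)C=C(C)C)c3c(c2O)C(=O)C[C@@H](c2ccccc2)O3)c(O)c1C | target

Total step count: 11 (including the one-step preparation of stannane 17).
Longest linear sequence: 9 steps (steps 1, 2, 4, 5, 6, 7, 8, 10, 11, from pentan-3-one).

Steps most likely to fail

Step 10. CO insertion and transmetalation at the doubly ortho-substituted C8–palladium bond may be slow, so that protodeiodination or direct coupling without CO competes. The fallback sets out from iodide 14. A Nozaki–Hiyama–Kishi addition to 3-methylbut-2-enal (CrCl2, NiCl2 cat., DMF, rt) is selective for the aldehyde over the C4 ketone. It should give (2S)-6-[(4-benzyloxy-6-ethyl-5-methyl-2-oxo-2H-pyran-3-yl)methyl]-8-(1-hydroxy-3-methylbut-2-enyl)-5,7-dimethoxy-2-phenylchroman-4-one F1 as a mixture of carbinol epimers. Oxidation of this allylic, benzylic alcohol with MnO2 in CH2Cl2 returns to the route at 18.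

Step 11. The C7 oxygen, once freed as its boron phenoxide, may add to the senecioyl enone and close a dimethylpyranone ring. Cleavage of the C7 methyl ether may also stall, or Lewis-acid opening of ring C may erode the C2 configuration. The fallback removes the Lewis acid from every stage at which the enone is present, and sets out from iodide 14.
- BBr3 (CH2Cl2, −78 → 0 °C) cleaves the two methyl ethers and the benzyl ether to give (2S)-6-[(6-ethyl-4-hydroxy-5-methyl-2-oxo-2H-pyran-3-yl)methyl]-5,7-dihydroxy-8-iodo-2-phenylchroman-4-one F2.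
- Ac2O/pyridine converts it into the corresponding 5,7-diacetoxy-6-[(4-acetoxypyranonyl)methyl] iodide, triacetate F3.
- Carbonylative Stille coupling with 17 under the conditions of step 10 gives (2S)-5,7-diacetoxy-6-[(4-acetoxy-6-ethyl-5-methyl-2-oxo-2H-pyran-3-yl)methyl]-8-(3-methylbut-2-enoyl)-2-phenylchroman-4-one F4.
- Near-neutral deacetylation (NH4OAc, MeOH/H2O, rt) returns to the route at target 19.

Step 7. The activated acid may lose the phenol by elimination or by heterolysis of the benzylic C–O bond, ring A may be trifluoroacetylated intermolecularly, or acid-mediated reversible opening may lower the enantiopurity. The fallback forms the same C4–C4a bond by an anionic Parham cyclisation and sets out from acid 11. NIS in MeCN iodinates one of the two equivalent carbons ortho to the ether oxygen to give (3S)-3-{4-[(4-benzyloxy-6-ethyl-5-methyl-2-oxo-2H-pyran-3-yl)methyl]-2-iodo-3,5-dimethoxyphenoxy}-3-phenylpropanoic acid F5. Treatment with n-BuLi (2.2 equiv, THF, −100 → −78 °C) forms the lithium carboxylate and effects iodine–lithium exchange. The aryllithium adds to the carboxylate, and aqueous work-up returns to the route at flavanone 13.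

Further compounds
F1 | step 10 | (2S)-6-[(4-benzyloxy-6-ethyl-5-methyl-2-oxo-2H-pyran-3-yl)methyl]-8-(1-hydroxy-3-methylbut-2-enyl)-5,7-dimethoxy-2-phenylchroman-4-one (carbinol epimers) | O=C1C[C@@H](c2ccccc2)Oc2c(C(O)C=C(C)C)c(OC)c(Cc3c(OCc4ccccc4)c(C)c(CC)oc3=O)c(OC)c21
F2 | step 11 | (2S)-6-[(6-ethyl-4-hydroxy-5-methyl-2-oxo-2H-pyran-3-yl)methyl]-5,7-dihydroxy-8-iodo-2-phenylchroman-4-one | O=C1C[C@@H](c2ccccc2)Oc2c(I)c(O)c(Cc3c(O)c(C)c(CC)oc3=O)c(O)c21
F3 | step 11 | (2S)-5,7-diacetoxy-6-[(4-acetoxy-6-ethyl-5-methyl-2-oxo-2H-pyran-3-yl)methyl]-8-iodo-2-phenylchroman-4-one | O=C1C[C@@H](c2ccccc2)Oc2c(I)c(OC(C)=O)c(Cc3c(OC(C)=O)c(C)c(CC)oc3=O)c(OC(C)=O)c21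
F4 | step 11 | (2S)-5,7-diacetoxy-6-[(4-acetoxy-6-ethyl-5-methyl-2-oxo-2H-pyran-3-yl)methyl]-8-(3-methylbut-2-enoyl)-2-phenylchroman-4-one | O=C1C[C@@H](c2ccccc2)Oc2c(C(=O)C=C(C)C)c(OC(C)=O)c(Cc3c(OC(C)=O)c(C)c(CC)oc3=O)c(OC(C)=O)c21
F5 | step 7 | (3S)-3-{4-[(4-benzyloxy-6-ethyl-5-methyl-2-oxo-2H-pyran-3-yl)methyl]-2-iodo-3,5-dimethoxyphenoxy}-3-phenylpropanoic acid | OC(=O)C[C@@H](c1ccccc1)Oc1cc(OC)c(Cc2c(OCc3ccccc3)c(C)c(CC)oc2=O)c(OC)c1I
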